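A small charge of substrate, 10 mM with 1.20 equiv of reagent, is a diluted copy of the ash run at 15 mM, with the same equivalents.

| flask | substrate | reagent | remark | time |
|---|---|---|---|---|
| ash | 15 mM | 1.2 equiv | run made earlier |  |
| flask | 10 mM | 1.20 equiv |  | 6.0 h |

ash run (percent of the substrate charged)

| time / min | mono adduct / % |
|---|---|
| 6.00 | 6.8 |
| 10.0 | 8.5 |
| 20.0 | 13.6 |
| 40.0 | 13.6 |
| 80.0 | 10.4 |

(scatter of a reading: 0.5 percentage points)

- the moment within 6.0 h at which there is most mono adduct
- the amount of mono adduct, in percent of the substrate charged, at that time
- earliest time at which at least nineteen twentieths of that best amount are there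
- latest time at which they still are



In the ash run the mono adduct reads 13.6% at 20.0 min and 13.6% at 40.0 min. These agree within the scatter, so I read its peak between them, near 30.0 min.

Two of us argue over how dilution moves that peak. Follow one mono adduct molecule: it is born from substrate, and it then waits at a fork. The forecast's maker sees no slowing in the ash readings and takes the steps as first order in substrate, with reagent out of the count: “dilution should not shift the timescale”. The forecast is therefore 0.52 h for the peak, 14.4% at it, and a window from 0.36 h to 0.73 h.

I hold that these steps are meetings with reagent, second order overall. At fixed equivalents, the wait for a partner then grows by the stretch 1.50, the ash c(substrate) over the flask's. So I put the flask's peak at 0.750 h.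

The flask peaks at 0.676 h with 12.1%, and its window runs from 0.461 h to 0.971 h. That peak is later than the forecast's and earlier than mine.

    substrate + reagent → mono adduct + released group (k = 0.0130 M⁻¹ s⁻¹)
    mono adduct → over-reaction product (k = 3.80 × 10⁻⁴ s⁻¹)
    reagent + mono adduct → bis adduct + released group (k = 0.0330 M⁻¹ s⁻¹)
    reagent + bis adduct → triple product + released group (k = 0.00850 M⁻¹ s⁻¹)

As charged, mono adduct here has a half-life of 0.49 h at the reagent exit and 0.51 h at its own exit to over-reaction product. That own exit, whose constant holds no concentration, is where the forecast's view is right. For the neighbouring flask at 40 mM, with the equivalents held, the stretch against ash is 0.375. Scaled by c(substrate) from this flask, the reagent exit as charged there has a half-life of 0.122 h, below the own exit. That neighbour's best amount of mono adduct is 17.5%, and it holds 33.9% over-reaction product after 6.00 h, against 46.6% in this flask.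

Readings and results come from a simulation with made-up constants; scatter was added.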